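Take the last beta reading at 90.0 s and subtract. 23.3% of the substrate has gone, 8.8% is target, and a leftover of 14 percentage points has not been read at all.

| setting | beta | Friday's | Thursday's |
|---|---|---|---|
| substrate | 0.20 M | 0.10 M | 0.10 M |
| first nucleophile | 0.50 M | 0.500 M | 0.500 M |
| second nucleophile | 0.11 M | 0.110 M | 0.110 M |
| remark | run made earlier |  |  |
| time |  | 15 min | 50 min |

beta run (percent of the substrate charged)

| time / s | target / % | substrate / % |
|---|---|---|
| 20.0 | 2.1 | 93.2 |
| 40.0 | 4.1 | 89.7 |
| 50.0 | 4.5 | 86.4 |
| 80.0 | 8.2 | 78.4 |
| 90.0 | 8.8 | 76.7 |

(readings scatter by 0.5 percentage points)



1. which of the two there is more of at the end, Friday's (target / other capture product)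
2. which of the two there is more of at the end, Thursday's (target / other capture product)
3. how much target is there at the end, in percent of the substrate charged: Friday's
4. how much target is there at the end, in percent of the substrate charged: Thursday's

Two chemists argue over that leftover, and both send it to other capture product. They agree on the clock. Read as first order, the beta substrate falls with 0.177 min⁻¹. So they reckon 93.0% consumed in Friday's flask and >99.9% in Thursday's.

The first chemist holds the target share of consumed substrate constant at the reading 37.8%, which carries the scatter. That gives 35.2% target on Friday's and 37.8% on Thursday's.

The second chemist objects that capture uses up second nucleophile, so the share must move. She defines a preference, the selectivity factor 7.49: the rate of capture by second nucleophile over that by first nucleophile, at equal concentrations. It is the leftover-to-target ratio times the beta ratio of charged c(first nucleophile) to c(second nucleophile), so it is a reading, carries the scatter, and counts the leftover as other capture product. She then takes the means between charge and end in the new flasks, c(first nucleophile) = 0.481 M and c(second nucleophile) = 0.0789 M. The share becomes 44.9%.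

I side with her: 41.8% target on Friday's and 44.9% on Thursday's, with other capture product ahead at 51.2% and 55.1%.

The forecast gives 33% and 35%, which are not my figures, and says “Other capture product dominates in both runs”.

Friday's flask gives 42.5% target and Thursday's 36.8%, more in both than other capture product, which stands at 24.2% and 24.5%. So both chemists put the wrong product ahead in both flasks. Thursday's target stood at 42.4% after 25.0 min, and Thursday's isomer of the product ends at 14.7%.

    substrate → intermediate (k = 0.00300 s⁻¹)
    first nucleophile + intermediate → target (k = 0.150 L mol⁻¹ s⁻¹)
    second nucleophile + intermediate → other capture product (k = 0.730 L mol⁻¹ s⁻¹)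
    intermediate → solvolysis product (k = 0.0330 s⁻¹)
    target ⇌ isomer of the product (K = 0.690, k = 1.90 × 10⁻⁴ s⁻¹)
    second nucleophile → decomposed reagent (k = 0.00240 s⁻¹)

Now take the neighbour of Thursday's charged with 0.20 M of first nucleophile. With 7.49, its share reckoned at the charges is 19.5%, and its share reckoned at mean concentrations is 26.7%. That flask ends with 21.9% target, less than its 32.8% other capture product.

Readings and results were generated by integration on assumed constants; noise was put on by code.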